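**Plan**
- Retrosynthetic cuts: the lower C-4 carbinol goes back to a ketone; the interflavan bond C-4(upper)–C-6(lower ring A) is cut as a tethered Friedel–Crafts bond; in each flavan unit the C-2–C-3 bond of ring C is cut, back to a benzyl ether of an ortho-hydroxyaryl glyoxal.
- Enabling feature: the O-1–CH2 group (future C-2, activated by O-1 and ring B) sits ortho on ring A to the C-3/C-4 vicinal dicarbonyl, so the excited dione can take its hydrogen and close ring C.
- Forward order: ring A (gallacetophenone) and ring B (a benzyl ether) are joined through O-1; ring C closes by C-2–C-3 formation to a racemic trans-dihydroflavonol; the two antipodes are parted and become upper and lower unit; a disiloxane tether, the interflavan bond, deprotection and a last reduction follow.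
- Stereochemistry: the target has antipodal C-2/C-3 in its two units, so a racemic key step wastes nothing. C-2/C-3 relative configuration (trans) comes from the ring closure; absolute configuration comes from a Ru-catalysed transfer-hydrogenation kinetic resolution.
- Upper C-4 (3,4-cis) is set by delivery of ring A from the O-3 face through the tether; lower C-4 (3,4-trans) by substrate-controlled hydride addition.
- Helpers: the C-4 ketone (chromophore, removed in the last step), the 4-methoxy leaving group, the disiloxane tether, benzyl ethers.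

Key step: step 4

Remark: the 4-methoxy donor made in step 6 is drawn as its 3,4-trans epimer; both C-4 epimers give the same cation later, so its C-4 configuration does not matter.

**Step 1**
Reactants: 1 2,3,4-trihydroxyacetophenone
Product: 2 1-[3,4-bis(benzyloxy)-2-hydroxyphenyl]ethan-1-one
Conditions: BnBr (2.1 equiv), K2CO3, acetone, reflux
Reagents that add atoms: benzyl bromide BrCc1ccccc1
Why: Williamson etherification; the 2-OH is hydrogen-bonded to the acetyl carbonyl and least nucleophilic, so two equivalents of halide should alkylate O-3 and O-4 only.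

**Step 2**
Reactants: 2 1-[3,4-bis(benzyloxy)-2-hydroxyphenyl]ethan-1-one; 3 4-(benzyloxy)benzyl chloride
Product: 4 1-[3,4-bis(benzyloxy)-2-{[4-(benzyloxy)phenyl]methoxy}phenyl]ethan-1-one
Conditions: K2CO3, KI (cat.), DMF, 70 °C
Reagents that add atoms: none
Why: Williamson etherification of the remaining chelated phenol with a reactive p-alkoxybenzyl chloride under more forcing conditions; this CH2 becomes C-2 and brings ring B.

**Step 3**
Reactants: 4 1-[3,4-bis(benzyloxy)-2-{[4-(benzyloxy)phenyl]methoxy}phenyl]ethan-1-one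
Product: 6 2-[3,4-bis(benzyloxy)-2-{[4-(benzyloxy)phenyl]methoxy}phenyl]-2-oxoacetaldehyde, via arylglyoxal hydrate 5 (not isolated)
Conditions: SeO2, 1,4-dioxane/H2O, 90 °C; then toluene, Dean–Stark
Reagents that add atoms: selenium dioxide O=[Se]=O
Why: Riley oxidation of the aryl methyl ketone to the arylglyoxal, which is dehydrated azeotropically; aryl benzyl ethers are not expected to be attacked.

**Step 4**
Reactants: 6 2-[3,4-bis(benzyloxy)-2-{[4-(benzyloxy)phenyl]methoxy}phenyl]-2-oxoacetaldehyde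
Product: 7 racemic trans-(2R,3R)/(2S,3S)-7,8-bis(benzyloxy)-2-[4-(benzyloxy)phenyl]-3-hydroxy-2,3-dihydro-4H-chromen-4-one
Conditions: hν (blue LEDs, about 440 nm), degassed benzene (0.01 M), 4 Å MS, rt
Reagents that add atoms: none
Why: Proposed new method: visible-light n→π* excitation of the vicinal dicarbonyl gives a triplet that takes a hydrogen from the O-1 methylene (1,7-hydrogen transfer to the aldehyde oxygen), and the triplet 1,6-biradical (benzylic C-2 radical, α-hydroxy-α-acyl C-3 radical) collapses after intersystem crossing to the C-2–C-3 bond. The closest known reaction type is the Norrish–Yang photocyclisation of ortho-alkyl and ortho-alkoxy aryl 1,2-diketones and of ortho-benzyloxyaryl ketones; an aldehyde-terminated dione closing a 3-hydroxychromanone is not an established case. Ring C closes as a six-membered ring by radical–radical recombination of the 1,6-biradical, not by a polar closure. At C-3 the hydroxyl should stay hydrogen-bonded to the C-4 carbonyl in the ring plane (equatorial) and at C-2 the aryl group should take the equatorial site of the closing half-chair, so the 2,3-trans racemate is expected; any cis isomer should epimerise at C-3 to trans on brief exposure to Et3N, and no absolute control is wanted because both antipodes are used. The step needs abstraction by the aldehyde oxygen (six-membered ring) and not by the ketone oxygen (five-membered benzofuranol), and only from the O-1 methylene: the s-trans dione with the C-4 carbonyl turned away from O-1 points the aldehyde oxygen at that CH2, and the other benzylic CH2 groups are out of reach.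

**Step 5**
Reactants: 7 racemic trans-7,8-bis(benzyloxy)-2-[4-(benzyloxy)phenyl]-3-hydroxy-2,3-dihydro-4H-chromen-4-one
Product: 8 (2S,3R,4S)-7,8-bis(benzyloxy)-2-[4-(benzyloxy)phenyl]-3,4-dihydro-2H-chromene-3,4-diol and 9 (2R,3R)-7,8-bis(benzyloxy)-2-[4-(benzyloxy)phenyl]-3-hydroxy-2,3-dihydro-4H-chromen-4-one (the unreduced antipode of 7, recovered)
Conditions: RuCl[(R,R)-TsDPEN](p-cymene) (1 mol %), HCO2H/Et3N (5:2), EtOAc, rt, stopped near half conversion; chromatography
Reagents that add atoms: none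
Why: Noyori–Ikariya asymmetric transfer hydrogenation run as a kinetic resolution: with the (R,R)-ligand hydride should go to the carbonyl face that gives the 4S carbinol, which for the (2S,3S)-ketone is also the substrate-preferred axial delivery (equatorial, 3,4-trans hydroxyl), so this antipode is the matched, fast-reacting one and the (2R,3R)-ketone is left.

**Step 6**
Reactants: 8 (2S,3R,4S)-7,8-bis(benzyloxy)-2-[4-(benzyloxy)phenyl]-3,4-dihydro-2H-chromene-3,4-diol
Product: 10 (2S,3R,4S)-7,8-bis(benzyloxy)-2-[4-(benzyloxy)phenyl]-4-methoxy-3,4-dihydro-2H-chromen-3-ol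
Conditions: PPTS (cat.), MeOH/CH2Cl2, rt
Reagents that add atoms: methanol CO
Why: Acid-catalysed SN1 methanolysis of the benzylic 4-OH through the cation stabilised by O-1 and the para 7-benzyloxy group gives a storable C-4 donor with only the 3-OH free.

**Step 7**
Reactants: 10 (2S,3R,4S)-7,8-bis(benzyloxy)-2-[4-(benzyloxy)phenyl]-4-methoxy-3,4-dihydro-2H-chromen-3-ol; 9 (2R,3R)-7,8-bis(benzyloxy)-2-[4-(benzyloxy)phenyl]-3-hydroxy-2,3-dihydro-4H-chromen-4-one
Product: 12 1-{[(2S,3R,4S)-7,8-bis(benzyloxy)-2-[4-(benzyloxy)phenyl]-4-methoxychroman-3-yl]oxy}-3-{[(2R,3R)-7,8-bis(benzyloxy)-2-[4-(benzyloxy)phenyl]-4-oxochroman-3-yl]oxy}-1,1,3,3-tetraisopropyldisiloxane, via chlorosilyl ether 11 (not isolated)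
Conditions: 10, TIPDSCl2 (3 equiv), imidazole, DMF, 0 °C to rt; excess dichloride removed in vacuo; then 9, imidazole, DMAP (cat.), DMF, 40 °C
Reagents that add atoms: 1,3-dichloro-1,1,3,3-tetraisopropyldisiloxane CC(C)[Si](Cl)(C(C)C)O[Si](Cl)(C(C)C)C(C)C
Why: Stepwise silyl ether formation as used to build temporary silicon tethers: the first Si–Cl takes the 3-OH of 10 and the second the α-ketol OH of 9 under non-basic conditions that leave all stereocentres untouched.

**Step 8**
Reactants: 12 disiloxane-linked heterodimer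
Product: 13 macrocyclic tetraisopropyldisiloxane-1,3-diyl 3-O/3-O-bridged (2R,3R)-7,8-bis(benzyloxy)-2-[4-(benzyloxy)phenyl]-6-{(2S,3R)-7,8-bis(benzyloxy)-2-[4-(benzyloxy)phenyl]chroman-4-yl}chroman-4-one with the new C-4 aryl bond α (cis to O-3 of the upper unit)
Conditions: TMSOTf (0.3 equiv), 4 Å MS, CH2Cl2 (0.001 M), −78 to −30 °C; Et3N quench
Reagents that add atoms: none
Why: Intramolecular Friedel–Crafts alkylation: TMSOTf ionises the 4-methoxy group to the flavan-4-yl cation stabilised by O-1 and the 7-benzyloxy group, and the disiloxane, anchored at O-3 on the α-face of the sofa-shaped cation and too short to pass round the edge of the heterocycle, should deliver C-6 of the lower ring A (the one free position ortho and para to ether oxygens and meta to the carbonyl) to that face only, setting the new centre 3,4-cis in a 12-membered ring, as in tethered Lewis-acid condensations of 2,3-trans flavans.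

**Step 9**
Reactants: 13 macrocyclic disiloxane
Product: 14 (2R,3R)-7,8-bis(benzyloxy)-2-[4-(benzyloxy)phenyl]-6-{(2S,3R)-7,8-bis(benzyloxy)-2-[4-(benzyloxy)phenyl]-3-hydroxychroman-4-yl}-3-hydroxychroman-4-one (upper 4-aryl bond α, 3,4-cis)
Conditions: HF·pyridine, THF/pyridine, 0 °C to rt
Reagents that add atoms: none
Why: Fluoride-driven cleavage of both Si–O bonds under buffered acidic conditions that spare the base-sensitive dihydroflavonol and the benzyl ethers.

**Step 10**
Reactants: 14 hexa-O-benzyl dimer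
Product: 15 (2R,3R)-3,7,8-trihydroxy-2-(4-hydroxyphenyl)-6-[(2S,3R,4R)-3,7,8-trihydroxy-2-(4-hydroxyphenyl)-3,4-dihydro-2H-chromen-4-yl]-2,3-dihydro-4H-chromen-4-one
Conditions: H2 (1 atm), Pd(OH)2 on carbon, THF/MeOH, rt
Reagents that add atoms: none
Why: Hydrogenolysis of the six aryl benzyl ethers; the electron-rich aryl ketone and the cyclic benzylic C-2–O-1 bonds should survive, and no benzylic 4-hydroxyl is yet present to be lost.

**Step 11**
Reactants: 15 hexaphenolic dimer ketone
Product: 16 (2R,3S,4R)-2-(4-hydroxyphenyl)-6-[(2S,3R,4R)-3,7,8-trihydroxy-2-(4-hydroxyphenyl)-3,4-dihydro-2H-chromen-4-yl]-3,4-dihydro-2H-chromene-3,4,7,8-tetrol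
Conditions: NaBH4 (excess), EtOH, 0 °C to rt, argon; then dilute AcOH to pH 6
Reagents that add atoms: none
Why: Borohydride reduction of a free-phenolic trans-dihydroflavonol: axial hydride delivery should give the equatorial 4-hydroxyl trans to the 3-hydroxyl (4R), the usual outcome for 2,3-trans-dihydroflavonols.

**Compound list**
1 | 2,3,4-trihydroxyacetophenone | CC(=O)c1ccc(O)c(O)c1O | starting material
2 | 1-[3,4-bis(benzyloxy)-2-hydroxyphenyl]ethan-1-one | CC(=O)c1ccc(OCc2ccccc2)c(OCc2ccccc2)c1O | intermediate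
3 | 4-(benzyloxy)benzyl chloride | ClCc1ccc(OCc2ccccc2)cc1 | starting material
4 | 1-[3,4-bis(benzyloxy)-2-{[4-(benzyloxy)phenyl]methoxy}phenyl]ethan-1-one | CC(=O)c1ccc(OCc2ccccc2)c(OCc2ccccc2)c1OCc1ccc(OCc2ccccc2)cc1 | intermediate
5 | arylglyoxal hydrate (2,2-dihydroxy-1-aryl-ethanone of 6) | OC(O)C(=O)c1ccc(OCc2ccccc2)c(OCc2ccccc2)c1OCc1ccc(OCc2ccccc2)cc1 | intermediate (not isolated)
6 | 2-[3,4-bis(benzyloxy)-2-{[4-(benzyloxy)phenyl]methoxy}phenyl]-2-oxoacetaldehyde | O=CC(=O)c1ccc(OCc2ccccc2)c(OCc2ccccc2)c1OCc1ccc(OCc2ccccc2)cc1 | intermediate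
7 | racemic trans-7,8-bis(benzyloxy)-2-[4-(benzyloxy)phenyl]-3-hydroxy-2,3-dihydro-4H-chromen-4-one (both antipodes written) | c1ccccc1COc1ccc([C@H]2Oc3c(ccc(OCc4ccccc4)c3OCc3ccccc3)C(=O)[C@@H]2O)cc1.c1ccccc1COc1ccc([C@@H]2Oc3c(ccc(OCc4ccccc4)c3OCc3ccccc3)C(=O)[C@H]2O)cc1 | intermediate
8 | (2S,3R,4S)-7,8-bis(benzyloxy)-2-[4-(benzyloxy)phenyl]-3,4-dihydro-2H-chromene-3,4-diol | c1ccccc1COc1ccc([C@@H]2Oc3c(ccc(OCc4ccccc4)c3OCc3ccccc3)[C@H](O)[C@H]2O)cc1 | intermediate
9 | (2R,3R)-7,8-bis(benzyloxy)-2-[4-(benzyloxy)phenyl]-3-hydroxy-2,3-dihydro-4H-chromen-4-one | c1ccccc1COc1ccc([C@H]2Oc3c(ccc(OCc4ccccc4)c3OCc3ccccc3)C(=O)[C@@H]2O)cc1 | intermediate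
10 | (2S,3R,4S)-7,8-bis(benzyloxy)-2-[4-(benzyloxy)phenyl]-4-methoxy-3,4-dihydro-2H-chromen-3-ol | c1ccccc1COc1ccc([C@@H]2Oc3c(ccc(OCc4ccccc4)c3OCc3ccccc3)[C@H](OC)[C@H]2O)cc1 | intermediate
11 | 3-O-(3-chloro-1,1,3,3-tetraisopropyldisiloxan-1-yl) ether of 10 | c1ccccc1COc1ccc([C@@H]2Oc3c(ccc(OCc4ccccc4)c3OCc3ccccc3)[C@H](OC)[C@H]2O[Si](C(C)C)(C(C)C)O[Si](Cl)(C(C)C)C(C)C)cc1 | intermediate (not isolated)
12 | disiloxane-linked heterodimer: O-3 of the (2S,3R,4S)-4-methoxyflavan and O-3 of the (2R,3R)-flavan-4-one joined through Si(iPr)2–O–Si(iPr)2 | c1ccccc1COc1ccc([C@@H]2Oc3c(ccc(OCc4ccccc4)c3OCc3ccccc3)[C@H](OC)[C@H]2O[Si](C(C)C)(C(C)C)O[Si](C(C)C)(C(C)C)O[C@@H]2[C@@H](c3ccc(OCc4ccccc4)cc3)Oc3c(ccc(OCc4ccccc4)c3OCc3ccccc3)C2=O)cc1 | intermediate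
13 | macrocyclic (4α→6)-linked hexa-O-benzyl dimer ketone with the 3-O/3-O tetraisopropyldisiloxane bridge; upper unit (2S,3R) with 3,4-cis, lower unit (2R,3R) | C(c1ccccc1)Oc1ccc([C@H]2Oc3c(cc([C@@H]4c5ccc(OCc6ccccc6)c(OCc6ccccc6)c5O[C@@H](c5ccc(OCc6ccccc6)cc5)[C@@H]4O[Si]7(C(C)C)C(C)C)c(OCc4ccccc4)c3OCc3ccccc3)C(=O)[C@@H]2O[Si](C(C)C)(C(C)C)O7)cc1 | intermediate
14 | (2R,3R)-7,8-bis(benzyloxy)-2-[4-(benzyloxy)phenyl]-6-{(2S,3R)-7,8-bis(benzyloxy)-2-[4-(benzyloxy)phenyl]-3-hydroxychroman-4-yl}-3-hydroxychroman-4-one, upper 4-aryl bond α (3,4-cis) | C(c1ccccc1)Oc1ccc([C@H]2Oc3c(cc([C@@H]4c5ccc(OCc6ccccc6)c(OCc6ccccc6)c5O[C@@H](c5ccc(OCc6ccccc6)cc5)[C@@H]4O)c(OCc4ccccc4)c3OCc3ccccc3)C(=O)[C@@H]2O)cc1 | intermediate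
15 | (2R,3R)-3,7,8-trihydroxy-2-(4-hydroxyphenyl)-6-[(2S,3R,4R)-3,7,8-trihydroxy-2-(4-hydroxyphenyl)-3,4-dihydro-2H-chromen-4-yl]-2,3-dihydro-4H-chromen-4-one | Oc1ccc([C@H]2Oc3c(cc([C@@H]4c5ccc(O)c(O)c5O[C@@H](c5ccc(O)cc5)[C@@H]4O)c(O)c3O)C(=O)[C@@H]2O)cc1 | intermediate
16 | (2R,3S,4R)-2-(4-hydroxyphenyl)-6-[(2S,3R,4R)-3,7,8-trihydroxy-2-(4-hydroxyphenyl)-3,4-dihydro-2H-chromen-4-yl]-3,4-dihydro-2H-chromene-3,4,7,8-tetrol | Oc1ccc([C@H]2Oc3c(cc([C@@H]4c5ccc(O)c(O)c5O[C@@H](c5ccc(O)cc5)[C@@H]4O)c(O)c3O)[C@@H](O)[C@@H]2O)cc1 | target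

**Step count and risks**
Total steps: 11. Longest linear sequence: 11 (steps 1–11; both flavan units come from racemic 7, so the route has no separate branch).

Steps most likely to fail:

1. Step 4 (proposed new method). The excited dione may abstract hydrogen through its ketone oxygen and close to a five-membered benzofuranol, may fragment by α-cleavage with loss of CO, or may close with poor 2,3-diastereocontrol. Fallback, from 2 back to 7, with known chemistry that closes ring C through O-1–C-2 instead: 2 is protected (MOMCl, iPr2NEt) as 1-[3,4-bis(benzyloxy)-2-(methoxymethoxy)phenyl]ethan-1-one F1. Claisen–Schmidt condensation with 4-(benzyloxy)benzaldehyde (KOH, EtOH) gives (E)-1-[3,4-bis(benzyloxy)-2-(methoxymethoxy)phenyl]-3-[4-(benzyloxy)phenyl]prop-2-en-1-one F2. Weitz–Scheffer epoxidation (H2O2, NaOH, MeOH/THF) gives the racemic trans-epoxy ketone F3. HCl in MeOH then removes the acetal, and the freed phenol opens the epoxide at the benzylic carbon with inversion to give racemic trans-dihydroflavonol 7.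

2. Step 8. The arene may add to the face trans to O-3, ring B of the lower unit may compete with the ketone-deactivated ring A, or the cation may oligomerise or eliminate before the 12-membered ring closes. Fallback, from 9 and 10 back to 14, without the tether: 9 is silylated (TESOTf, 2,6-lutidine) to (2R,3R)-7,8-bis(benzyloxy)-2-[4-(benzyloxy)phenyl]-3-(triethylsilyloxy)chroman-4-one F4. Intermolecular TMSOTf condensation of 10 with excess F4 (CH2Cl2, −78 to −20 °C) should give both C-4 epimers, from which the 3,4-cis (4α→6) dimer 3-O-triethylsilyl ether F5 is separated by chromatography. HF·pyridine then gives 14.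

3. Step 5. The selectivity factor of the transfer hydrogenation may be low, or C-3 may epimerise under the amine/formate medium and erode both products. Fallback, from 7 back to 8 and 9: racemic 7 is resolved by preparative chromatography on a cellulose tris(3,5-dimethylphenylcarbamate) phase into 9 and its antipode (2S,3S)-7,8-bis(benzyloxy)-2-[4-(benzyloxy)phenyl]-3-hydroxy-2,3-dihydro-4H-chromen-4-one F6. F6 is reduced with NaBH4 (MeOH/THF, 0 °C) to the 3,4-trans diol 8.

**Further compounds**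
F1 | step 4 | 1-[3,4-bis(benzyloxy)-2-(methoxymethoxy)phenyl]ethan-1-one | CC(=O)c1ccc(OCc2ccccc2)c(OCc2ccccc2)c1OCOC
F2 | step 4 | (E)-1-[3,4-bis(benzyloxy)-2-(methoxymethoxy)phenyl]-3-[4-(benzyloxy)phenyl]prop-2-en-1-one | O=C(/C=C/c1ccc(OCc2ccccc2)cc1)c1ccc(OCc2ccccc2)c(OCc2ccccc2)c1OCOC
F3 | step 4 | racemic trans-[3-(4-(benzyloxy)phenyl)oxiran-2-yl][3,4-bis(benzyloxy)-2-(methoxymethoxy)phenyl]methanone (both antipodes written) | O=C([C@H]1O[C@@H]1c1ccc(OCc2ccccc2)cc1)c1ccc(OCc2ccccc2)c(OCc2ccccc2)c1OCOC.O=C([C@@H]1O[C@H]1c1ccc(OCc2ccccc2)cc1)c1ccc(OCc2ccccc2)c(OCc2ccccc2)c1OCOC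
F4 | step 8 | (2R,3R)-7,8-bis(benzyloxy)-2-[4-(benzyloxy)phenyl]-3-(triethylsilyloxy)chroman-4-one | c1ccccc1COc1ccc([C@H]2Oc3c(ccc(OCc4ccccc4)c3OCc3ccccc3)C(=O)[C@@H]2O[Si](CC)(CC)CC)cc1
F5 | step 8 | 3-O-triethylsilyl ether (lower unit) of the 3,4-cis (4α→6) hexa-O-benzyl dimer ketone 14 | C(c1ccccc1)Oc1ccc([C@H]2Oc3c(cc([C@@H]4c5ccc(OCc6ccccc6)c(OCc6ccccc6)c5O[C@@H](c5ccc(OCc6ccccc6)cc5)[C@@H]4O)c(OCc4ccccc4)c3OCc3ccccc3)C(=O)[C@@H]2O[Si](CC)(CC)CC)cc1
F6 | step 5 | (2S,3S)-7,8-bis(benzyloxy)-2-[4-(benzyloxy)phenyl]-3-hydroxy-2,3-dihydro-4H-chromen-4-one | c1ccccc1COc1ccc([C@@H]2Oc3c(ccc(OCc4ccccc4)c3OCc3ccccc3)C(=O)[C@H]2O)cc1
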